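## The problem

The target 34 is a germacranolide: a ten-membered carbocycle (C1–C10) trans-fused across C6–C7 to an α-methylene-γ-butyrolactone (O–C6, C7, C11=C13, C12=O). It carries a ketone at C1, a free carbinol at C3, an angelate at C8 and a tertiary acetate on the fully substituted C10. The six stereocentres fall into three groups: the C3/C4 pair, the contiguous C6/C7/C8 triad, and the isolated C10. C10 and C4 have no neighbour that could set them and are best taken from the chiral pool. C7 and C8 can be controlled from C6 through the five-membered ring. C3 can lean on C4 only through a Felkin–Anh preference, so it needs a reagent-controlled reserve. The exocyclic enoate is a Michael acceptor. The angelate isomerises to the tiglate when its acyl group is activated by nucleophilic catalysts. The β-hydroxy ketone next to a tertiary acetate is open to retro-aldol cleavage, elimination and acyl shift, and the lactone can migrate to O8 while the C8 hydroxyl is free. Strong bases, hydrides and nucleophiles are therefore excluded late in the route. The carbocycle holds no ring alkene, so the closure has to form a C–C single bond or pass through a masked function. The array C10(OAc)–C1(=O)–C2H2–C3(OH) is the water adduct of a propargylic acetate C10(OAc)–C1≡C2. Its terminal carbon C2 can add as an acetylide to a C3 aldehyde, and the C10 acetate sits where it can hand oxygen to C1.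

## Retrosynthesis

**C1 ketone to alkyne (34 ⇒ 33 ⇒ 31 ⇒ 30).** No C–C bond is cut. The C1 carbonyl and the C2 methylene are traced back to the C1≡C2 triple bond of cycloalkynol 30, with the C3 hydroxyl silylated for the hydration (31 → 33) and freed at the end. The neighbouring choice, a macro-aldol between a C1 methyl ketone and the C3 aldehyde, would close a ten-membered ring reversibly. The alkyne turns the closure into an irreversible carbonyl addition. The forward reaction must place the oxygen on C1 and not on C2; the C10 acetate is relied on for that.

**Ring closure (30 ⇒ 28).** The C2–C3 bond is cut, giving the seco iodoalkyne aldehyde 28. Cutting C3–C4 would create two stereocentres in the closing step. Cutting C1–C10 or C9–C10 would form the quaternary centre in a macrocyclisation. Cuts inside C5–C8 would open the lactone triad. With C2–C3 as the last bond, five of six stereocentres and all three esters are in place in an open chain. The forward step must add an alkynyl metal to an aldehyde in the presence of a lactone, two esters and an enoate, choose the correct face of the α-methyl aldehyde, and outrun oligomerisation.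

**Functional group adjustments (28 ⇒ 27 ⇒ 26 ⇒ 25 ⇒ 24 ⇒ 21).** No skeletal bond is cut. The aldehyde comes from the silyl ether 26 through alcohol 27, the iodoalkyne from the terminal alkyne 25, the acetate from the tertiary alcohol 24, and the angelate from the diol 21. The order is fixed by reactivity: the secondary C8 hydroxyl is acylated before the tertiary one, the iodide is put on after all acylations, and the aldehyde is unveiled last.

**Lactone triad (21 ⇒ 12 + 19).** The C7–C8 bond is cut between the bromomethyl butenolide 12 and the hydroxy alkynal 19. The neighbouring cut C6–C7 would need an open-chain allyl reagent with C8 already set, which means an extra stereoselective homologation and weaker acyclic control. A cut at C8–C9 would need a C9 carbanion β to the C10 oxygen, which would eliminate. The chosen cut gives two fragments of similar size, and C6 controls both new centres through the ring. The forward reaction must bond through the γ-carbon C7, on the face away from the C6 side chain, with an anti relationship to C8, and must restore the exocyclic methylene.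

**Butenolide fragment (12 ⇒ 11 ⇒ 8 ⇒ 7 ⇒ 5 ⇒ 2 + 3 ⇒ 1).** The bromide 12 comes from the alcohol 11. C13 and the C7=C11 unsaturation are put on the saturated lactone 7 through its selenide 8. The lactone 7 arises from the keto ester 5 by asymmetric hydrogenation, the only catalyst-set centre of the route (C6). The C5–C6 bond of 5 is cut to the protected bromide 2 and methyl succinyl chloride 3, and 2 comes from the commercial bromo alcohol 1. Setting C6 on a saturated lactone avoids any base once the butenolide, whose C6–H is then acidic, exists.

**Alkyne fragment (19 ⇒ 18 ⇒ 17 ⇒ 16 ⇒ 14 ⇒ 13).** The C1≡C2 bond is cut by one-carbon homologation of lactol 17. Everything else is oxidation-state change on the carbon chain of (R)-citramalic acid 13, which delivers C8, C9, C10 with its methyl group, and C1. Its carboxyl groups are told apart through the dioxolanone 14 and the lactone 16. The tertiary hydroxyl is never protected and is acetylated only at 24.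

## Roads not taken

Alternative 1: The cut is through C1–C2 and O–C3. In the forward sense a C1 nitrile oxide, generated from the aldoxime function with NaOCl, adds across a C2=C3 vinyl terminus and closes the carbocycle and an isoxazoline together, giving the bridged isoxazoline A1. Its merit is that the cycloaddition fixes which carbon carries the ketone and which the carbinol, and N–O cleavage (for example with Mo(CO)6) then reveals the β-hydroxy ketone directly. The nitrile oxide sits on a tertiary carbon and should dimerise slowly. The weak points for this target lie elsewhere. The exocyclic enoate is itself a dipolarophile and is oxidant-sensitive, so C13 is carried as a silyloxymethyl group in A1 and the methylene has to be regenerated by elimination next to a β-hydroxy ketone. The face of the alkene is chosen only by the allylic C4 methyl group in a medium-ring transition state, and a wrong C3 cannot be repaired without undoing the isoxazoline. In the regiochemistry of oxygenation this road is better than the chosen plan, whose hydration depends on the direction of acetate participation. The chosen plan sets against this that the methylene lactone travels unmasked, that C3 can be reset by oxidation and transfer hydrogenation, and that a hydroxyl-directed hydrosilylation stands in reserve for the hydration.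

Alternative 2: The cut is the C3–C4 bond, formed while a C1–C6 bond of a six-membered ring breaks. KH with 18-crown-6 forms the tertiary alkoxide, which rearranges through a chair in an anionic oxy-Cope shift and expands the ring to the (E)-cyclodec-5-enone A2. Ring expansion needs no high dilution and pays no entropic penalty, and the chair transfers alkene geometry into C3 and C4. In ring formation this is the better road. Its weak points are what follows. The C5=C6 alkene has to be converted into the C6–O bond and a C5 methylene with regio- and stereocontrol on a flexible ring. The C3 silicon has to be oxidised to the hydroxyl under electrophilic conditions beside a 1,1-disubstituted alkene. KH excludes every ester, so the acetate, the angelate and the whole lactone are built after the key step from the MOM, silyl and PMB ethers of A2. The chosen plan sets against the easier ring formation that nothing but hydration and one deprotection remains after its closure.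

Alternative 3: The cut is through O–C12 and C12–C11. PdCl2 with SnCl2 and PPh3 under CO joins the C6 hydroxyl, CO and a C7 ethynyl group into the methylene lactone, giving the 3-O-triethylsilyl ether A3. A3 is the same compound as 33 of the chosen route. The merit is real: the Michael acceptor is made one step before the end and need not survive any earlier chemistry, whereas the chosen route carries it through ten steps. Against this, the carbonylation does not form the ten-membered ring. The ring would have to be closed beforehand with a free C6 hydroxyl and a second alkyne at C7 present. The trans relation of C6–O and C7 would have to be set on the macrocycle without the lactone, and the lactone would no longer be available as the control element for C7 and C8. The chosen plan creates the methylene lactone together with C7 and C8 in one chromium-mediated step and relies on the inertness of organochromium reagents and cationic gold towards enoates.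

Key step: step 18

Remark: atoms are labelled with germacrane numbers throughout. CIP descriptors follow each structure's own substituent ranking, so several change along the route without inversion. (R)-3-Bromo-2-methylpropan-1-ol is taken as the commercial form of the C3–C5 unit; it is the bromination–reduction product of the (S)-Roche ester.

## Route

Step 1
Reactants: 1 (R)-3-bromo-2-methylpropan-1-ol
Product: 2 (R)-(3-bromo-2-methylpropoxy)(tert-butyl)diphenylsilane
Conditions: t-BuPh2SiCl, imidazole, DMF, rt
Reagents that add atoms: tert-butyl(chloro)diphenylsilane, CC(C)(C)[Si](Cl)(c1ccccc1)c1ccccc1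
Why: Standard silylation of a primary alcohol; the TBDPS ether is chosen because it has to outlast Grignard formation, hydrogenation, enolate chemistry and two chromium steps and still leave with buffered fluoride.

Step 2
Reactants: 2 (R)-(3-bromo-2-methylpropoxy)(tert-butyl)diphenylsilane; 3 methyl 4-chloro-4-oxobutanoate
Product: 5 methyl (S)-7-(tert-butyldiphenylsilyloxy)-6-methyl-4-oxoheptanoate, via Grignard reagent 4 (not isolated)
Conditions: Mg, THF, 40 °C; then 3, Fe(acac)3 (3 mol%), THF, −78 °C
Reagents that add atoms: none
Why: Iron-catalysed acylation of a primary alkyl Grignard reagent by an acid chloride is faster than attack on the methyl ester and forms the C5–C6 bond. C4 is β to the new ketone and cannot epimerise.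

Step 3
Reactants: 5 methyl (S)-7-(tert-butyldiphenylsilyloxy)-6-methyl-4-oxoheptanoate
Product: 7 (S)-5-[(S)-3-(tert-butyldiphenylsilyloxy)-2-methylpropyl]dihydrofuran-2(3H)-one, via hydroxy ester 6 (not isolated)
Conditions: RuCl2[(R)-BINAP] (0.5 mol%), H2 (100 atm), EtOH, 35 °C; then TsOH (cat.), toluene, 50 °C
Reagents that add atoms: none
Why: Noyori asymmetric hydrogenation of a 4-oxo ester, in which the ester binds ruthenium and the ligand decides the face of hydride delivery, sets C6. The (R)-ligand is chosen by analogy with the sense known for β-keto esters and 4-oxoalkanoates, and acid then closes the γ-lactone.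

Step 4
Reactants: 7 (S)-5-[(S)-3-(tert-butyldiphenylsilyloxy)-2-methylpropyl]dihydrofuran-2(3H)-one
Product: 8 (5R)-5-[(S)-3-(tert-butyldiphenylsilyloxy)-2-methylpropyl]-3-(phenylselanyl)dihydrofuran-2(3H)-one (both C11 epimers)
Conditions: LiN(i-Pr)2, THF, −78 °C; then PhSeCl
Reagents that add atoms: benzeneselenenyl chloride, Cl[Se]c1ccccc1
Why: Selenenylation of a lactone enolate at C11; the configuration at C11 is irrelevant because the centre becomes trigonal in step 5.

Step 5
Reactants: 8 (5R)-5-[(S)-3-(tert-butyldiphenylsilyloxy)-2-methylpropyl]-3-(phenylselanyl)dihydrofuran-2(3H)-one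
Product: 11 (R)-5-[(S)-3-(tert-butyldiphenylsilyloxy)-2-methylpropyl]-3-(hydroxymethyl)furan-2(5H)-one, via hydroxymethyl selenide 9 (not isolated), via selenoxide 10 (not isolated)
Conditions: LiN(i-Pr)2, THF, −78 °C; CH2O (gas); then H2O2 (30% aq.), pyridine, CH2Cl2, 0 °C to rt
Reagents that add atoms: formaldehyde, C=O
Why: Aldol addition of the α-seleno enolate to formaldehyde brings in C13. Selenoxide syn-elimination avoids the carbinol carbon and takes the C7 hydrogen, giving the endocyclic C7=C11 butenolide under neutral conditions that leave the now acidic C6–H alone.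

Step 6
Reactants: 11 (R)-5-[(S)-3-(tert-butyldiphenylsilyloxy)-2-methylpropyl]-3-(hydroxymethyl)furan-2(5H)-one
Product: 12 (R)-3-(bromomethyl)-5-[(S)-3-(tert-butyldiphenylsilyloxy)-2-methylpropyl]furan-2(5H)-one
Conditions: CBr4, PPh3, CH2Cl2, 0 °C
Reagents that add atoms: tetrabromomethane, BrC(Br)(Br)Br
Why: Appel bromination of a primary allylic alcohol; no amine base is present, so C6 cannot epimerise through the 2-hydroxyfuran tautomer.

Step 7
Reactants: 13 (R)-citramalic acid [(R)-2-hydroxy-2-methylbutanedioic acid]
Product: 14 2-[(R)-2,2,4-trimethyl-5-oxo-1,3-dioxolan-4-yl]acetic acid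
Conditions: Me2C(OMe)2, TsOH (cat.), rt
Reagents that add atoms: 2,2-dimethoxypropane, COC(C)(C)OC
Why: Acetonide formation ties the α-hydroxy acid into a dioxolanone and leaves only the C8 carboxyl free, as known for malic acid.

Step 8
Reactants: 14 2-[(R)-2,2,4-trimethyl-5-oxo-1,3-dioxolan-4-yl]acetic acid
Product: 16 (R)-3-hydroxy-3-methyldihydrofuran-2(3H)-one, via hydroxyethyl dioxolanone 15 (not isolated)
Conditions: BH3·SMe2, THF, 0 °C to rt; MeOH; then TsOH (cat.), CH2Cl2, rt
Reagents that add atoms: none
Why: Borane reduces the free carboxylic acid much faster than the dioxolanone carbonyl. The C8 alcohol then closes the five-membered lactone under acid with loss of acetone, and the quaternary C10 is not touched.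

Step 9
Reactants: 16 (R)-3-hydroxy-3-methyldihydrofuran-2(3H)-one
Product: 17 (3R)-3-methyloxolane-2,3-diol (lactol, both anomers)
Conditions: i-Bu2AlH (2.2 equiv), CH2Cl2, −78 °C
Reagents that add atoms: none
Why: Half-reduction of a lactone to the lactol; the tetrahedral aluminium hemiacetal survives at −78 °C, and the extra equivalent is consumed by the tertiary hydroxyl.

Step 10
Reactants: 17 (3R)-3-methyloxolane-2,3-diol
Product: 18 (R)-3-methylpent-4-yne-1,3-diol
Conditions: dimethyl (1-diazo-2-oxopropyl)phosphonate, K2CO3, MeOH, 0 °C to rt
Reagents that add atoms: dimethyl (1-diazo-2-oxopropyl)phosphonate, COP(=O)(OC)C(=[N+]=[N-])C(C)=O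
Why: Seyferth–Gilbert homologation in the Ohira–Bestmann form acts on the open hydroxy aldehyde tautomer of the lactol and adds C2. C10 has no hydrogen and cannot epimerise under the carbonate base.

Step 11
Reactants: 18 (R)-3-methylpent-4-yne-1,3-diol
Product: 19 (R)-3-hydroxy-3-methylpent-4-ynal
Conditions: TEMPO (cat.), PhI(OAc)2, CH2Cl2, rt; used at once as a crude solution
Reagents that add atoms: none
Why: Oxoammonium oxidation takes only the primary alcohol; the medium is not basic, so the β-hydroxy aldehyde should neither dehydrate nor undergo retro-aldol cleavage before use.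

Step 12
Reactants: 12 (R)-3-(bromomethyl)-5-[(S)-3-(tert-butyldiphenylsilyloxy)-2-methylpropyl]furan-2(5H)-one; 19 (R)-3-hydroxy-3-methylpent-4-ynal
Product: 21 (4R,5R)-5-[(S)-3-(tert-butyldiphenylsilyloxy)-2-methylpropyl]-4-[(1S,3R)-1,3-dihydroxy-3-methylpent-4-yn-1-yl]-3-methylidenedihydrofuran-2(3H)-one, via allylchromium reagent 20 (not isolated)
Conditions: CrCl2 (4 equiv), THF, 0 °C to rt; aq. NH4Cl
Reagents that add atoms: none
Why: Nozaki–Hiyama allylation: divalent chromium inserts into the C–Br bond and the 2-(alkoxycarbonyl)allyl chromium reagent adds to the aldehyde through its γ-carbon C7 in a closed chair, which regenerates the exocyclic methylene. The chair forms on the ring face away from the C6 side chain (trans-lactone, C7), and the ring-locked E geometry with the aldehyde residue equatorial gives the anti adduct (C8).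

Step 13
Reactants: 21 (4R,5R)-5-[(S)-3-(tert-butyldiphenylsilyloxy)-2-methylpropyl]-4-[(1S,3R)-1,3-dihydroxy-3-methylpent-4-yn-1-yl]-3-methylidenedihydrofuran-2(3H)-one; 22 angelic acid [(Z)-2-methylbut-2-enoic acid]
Product: 24 C8 angelate of 21 (C10 hydroxyl free), via mixed anhydride 23 (not isolated)
Conditions: 22, 2,4,6-Cl3C6H2COCl, Et3N, toluene, rt; then 21, 75 °C
Reagents that add atoms: none
Why: Yamaguchi-type mixed-anhydride esterification run without a nucleophilic catalyst is the established way to transfer the angeloyl group with its Z geometry intact. Only the secondary C8 hydroxyl reacts; the tertiary propargylic one is inert.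

Step 14
Reactants: 24 C8 angelate of 21
Product: 25 C10 acetate of 24 (terminal alkyne)
Conditions: Ac2O, Et3N, DMAP (cat.), CH2Cl2, rt
Reagents that add atoms: acetic anhydride, CC(=O)OC(C)=O
Why: DMAP-catalysed acetylation; a tertiary propargylic alcohol is acylated readily because the alkyne arm is sterically slim, and the ester already in place is not an activated acyl species and should keep its geometry.

Step 15
Reactants: 25 C10 acetate of 24
Product: 26 iodoalkyne (C2–I) of 25
Conditions: N-iodosuccinimide, AgNO3 (cat.), acetone, rt, dark
Reagents that add atoms: N-iodosuccinimide, O=C1CCC(=O)N1I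
Why: Silver-catalysed electrophilic iodination of a terminal alkyne through the silver acetylide; neutral conditions spare the enoate, both esters and the silyl ether.

Step 16
Reactants: 26 iodoalkyne of 25
Product: 27 C3 primary alcohol (silyl group removed from 26)
Conditions: HF·pyridine, pyridine, THF, 0 °C to rt
Reagents that add atoms: none
Why: Fluoride cleavage of the Si–O bond under buffered, weakly acidic conditions that avoid the acyl migration and conjugate addition a basic fluoride source could cause.

Step 17
Reactants: 27 C3 primary alcohol
Product: 28 seco iodoalkyne aldehyde, (4S,6R,7S,8S,10R)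
Conditions: Dess–Martin periodinane, NaHCO3, CH2Cl2, 0 °C to rt
Reagents that add atoms: none
Why: Buffered Dess–Martin oxidation gives the α-methyl aldehyde without epimerising C4 and does not touch the iodoalkyne.

Step 18
Reactants: 28 seco iodoalkyne aldehyde
Product: 30 ten-membered cycloalkynol, (3R,4S,6R,7S,8S,10R), via alkynylchromium species 29 (not isolated)
Conditions: CrCl2 (8 equiv), NiCl2 (0.1 equiv), THF, rt; slow addition of 28 to a final 0.002 M
Reagents that add atoms: none
Why: Intramolecular Nozaki–Hiyama–Kishi reaction: nickel, reduced to the zerovalent state by CrCl2, adds oxidatively to the C2–I bond, transmetalation passes the alkynyl group to trivalent chromium, and the alkynylchromium species 29 adds to the C3 carbonyl. The closest known reaction type is the NHK macrocyclisation of ω-iodoalkynyl aldehydes to nine- and ten-membered cycloalkynols. The single ring, the ten-membered carbocycle, closes by 10-exo-trig 1,2-addition forming C2–C3. The new stereocentre C3 is controlled by the C4 methyl group in the Felkin–Anh sense (attack anti to the C5 branch, past hydrogen), which gives the 3,4-syn alcohol. Chemoselectivity rests on the reagent: alkynylchromium compounds add to aldehydes but not to lactones, esters or enoates, and nickel inserts only into the C(sp)–I bond. Ring closure has to beat oligomerisation; high dilution with slow addition provides for that, and the trans-lactone and the quaternary C10 bend the chain towards the aldehyde. The acetate cannot shift to the new alkoxide because the linear alkyne holds O10 and O3 apart.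

Step 19
Reactants: 30 ten-membered cycloalkynol
Product: 31 C3 triethylsilyl ether of 30
Conditions: Et3SiCl, imidazole, CH2Cl2, 0 °C
Reagents that add atoms: chlorotriethylsilane, CC[Si](Cl)(CC)CC
Why: Silylation keeps the propargylic hydroxyl from capturing the cationic intermediate of step 20 or entering a Meyer–Schuster shift; its oxygen at C3 also makes C2 the less favourable site for nucleophilic attack.

Step 20
Reactants: 31 C3 triethylsilyl ether of 30
Product: 33 3-O-triethylsilyl ether of the target, via alkylidene dioxolanylium ion 32 (not isolated)
Conditions: Ph3PAuNTf2 (5 mol%), H2O (3 equiv), 1,4-dioxane, rt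
Reagents that add atoms: water, O
Why: Gold-catalysed hydration with neighbouring-group participation: the acetate carbonyl oxygen attacks the gold-bound alkyne at C1 (5-exo-dig) anti to the metal, and protodeauration gives the dioxolanylium ion 32. Water adds to its cationic carbon and the ring opens at the enol oxygen, so the new carbonyl sits at C1 and the acetate stays on O10.

Step 21
Reactants: 33 3-O-triethylsilyl ether of the target
Product: 34 CNP0141210.5, (3S,4S,6R,7S,8S,10R)
Conditions: HF·pyridine, pyridine, THF, 0 °C
Reagents that add atoms: none
Why: Buffered fluoride desilylation frees the β-hydroxy ketone without the base that would trigger retro-aldol cleavage, elimination or acetate migration.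

## Compound list

1 | (R)-3-bromo-2-methylpropan-1-ol | BrC[C@H](C)CO | starting material
2 | (R)-(3-bromo-2-methylpropoxy)(tert-butyl)diphenylsilane | BrC[C@H](C)CO[Si](c1ccccc1)(c1ccccc1)C(C)(C)C | intermediate
3 | methyl 4-chloro-4-oxobutanoate | COC(=O)CCC(Cl)=O | starting material
4 | [(R)-3-(tert-butyldiphenylsilyloxy)-2-methylpropyl]magnesium bromide | Br[Mg]C[C@H](C)CO[Si](c1ccccc1)(c1ccccc1)C(C)(C)C | intermediate
5 | methyl (S)-7-(tert-butyldiphenylsilyloxy)-6-methyl-4-oxoheptanoate | COC(=O)CCC(=O)C[C@H](C)CO[Si](c1ccccc1)(c1ccccc1)C(C)(C)C | intermediate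
6 | methyl (4S,6S)-7-(tert-butyldiphenylsilyloxy)-4-hydroxy-6-methylheptanoate | COC(=O)CC[C@H](O)C[C@H](C)CO[Si](c1ccccc1)(c1ccccc1)C(C)(C)C | intermediate
7 | (S)-5-[(S)-3-(tert-butyldiphenylsilyloxy)-2-methylpropyl]dihydrofuran-2(3H)-one | O=C1CC[C@@H](C[C@H](C)CO[Si](c2ccccc2)(c2ccccc2)C(C)(C)C)O1 | intermediate
8 | (5R)-5-[(S)-3-(tert-butyldiphenylsilyloxy)-2-methylpropyl]-3-(phenylselanyl)dihydrofuran-2(3H)-one, both C3 epimers | O=C1C([Se]c2ccccc2)C[C@@H](C[C@H](C)CO[Si](c3ccccc3)(c3ccccc3)C(C)(C)C)O1 | intermediate
9 | (5R)-5-[(S)-3-(tert-butyldiphenylsilyloxy)-2-methylpropyl]-3-(hydroxymethyl)-3-(phenylselanyl)dihydrofuran-2(3H)-one | O=C1C(CO)([Se]c2ccccc2)C[C@@H](C[C@H](C)CO[Si](c3ccccc3)(c3ccccc3)C(C)(C)C)O1 | intermediate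
10 | selenoxide of 9, (5R)-3-(hydroxymethyl)-3-(phenylseleninyl) lactone | O=C1C(CO)([Se](=O)c2ccccc2)C[C@@H](C[C@H](C)CO[Si](c3ccccc3)(c3ccccc3)C(C)(C)C)O1 | intermediate
11 | (R)-5-[(S)-3-(tert-butyldiphenylsilyloxy)-2-methylpropyl]-3-(hydroxymethyl)furan-2(5H)-one | OCC1=C[C@@H](C[C@H](C)CO[Si](c2ccccc2)(c2ccccc2)C(C)(C)C)OC1=O | intermediate
12 | (R)-3-(bromomethyl)-5-[(S)-3-(tert-butyldiphenylsilyloxy)-2-methylpropyl]furan-2(5H)-one | BrCC1=C[C@@H](C[C@H](C)CO[Si](c2ccccc2)(c2ccccc2)C(C)(C)C)OC1=O | intermediate
13 | (R)-citramalic acid, (R)-2-hydroxy-2-methylbutanedioic acid | OC(=O)C[C@@](C)(O)C(O)=O | starting material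
14 | 2-[(R)-2,2,4-trimethyl-5-oxo-1,3-dioxolan-4-yl]acetic acid | OC(=O)C[C@@]1(C)OC(C)(C)OC1=O | intermediate
15 | (R)-5-(2-hydroxyethyl)-2,2,5-trimethyl-1,3-dioxolan-4-one | OCC[C@@]1(C)OC(C)(C)OC1=O | intermediate
16 | (R)-3-hydroxy-3-methyldihydrofuran-2(3H)-one | O=C1OCC[C@@]1(C)O | intermediate
17 | (3R)-3-methyloxolane-2,3-diol, both anomers | OC1OCC[C@@]1(C)O | intermediate
18 | (R)-3-methylpent-4-yne-1,3-diol | C#C[C@](C)(O)CCO | intermediate
19 | (R)-3-hydroxy-3-methylpent-4-ynal | C#C[C@](C)(O)CC=O | intermediate
20 | {[(R)-5-[(S)-3-(tert-butyldiphenylsilyloxy)-2-methylpropyl]-2-oxo-2,5-dihydrofuran-3-yl]methyl}chromium dichloride | Cl[Cr](Cl)CC1=C[C@@H](C[C@H](C)CO[Si](c2ccccc2)(c2ccccc2)C(C)(C)C)OC1=O | intermediate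
21 | (4R,5R)-5-[(S)-3-(tert-butyldiphenylsilyloxy)-2-methylpropyl]-4-[(1S,3R)-1,3-dihydroxy-3-methylpent-4-yn-1-yl]-3-methylidenedihydrofuran-2(3H)-one | C=C1C(=O)O[C@H](C[C@H](C)CO[Si](c2ccccc2)(c2ccccc2)C(C)(C)C)[C@H]1[C@@H](O)C[C@@](C)(O)C#C | intermediate
22 | angelic acid, (Z)-2-methylbut-2-enoic acid | C/C=C(/C)C(=O)O | starting material
23 | (Z)-2-methylbut-2-enoic 2,4,6-trichlorobenzoic anhydride | C/C=C(/C)C(=O)OC(=O)c1c(Cl)cc(Cl)cc1Cl | intermediate
24 | (1S,3R)-1-[(2R,3S)-2-[(S)-3-(tert-butyldiphenylsilyloxy)-2-methylpropyl]-4-methylidene-5-oxooxolan-3-yl]-3-hydroxy-3-methylpent-4-yn-1-yl (Z)-2-methylbut-2-enoate | C=C1C(=O)O[C@H](C[C@H](C)CO[Si](c2ccccc2)(c2ccccc2)C(C)(C)C)[C@H]1[C@@H](OC(=O)/C(C)=C\C)C[C@@](C)(O)C#C | intermediate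
25 | C10 acetate of 24 (terminal alkyne, silyl ether, angelate, methylene lactone) | C=C1C(=O)O[C@H](C[C@H](C)CO[Si](c2ccccc2)(c2ccccc2)C(C)(C)C)[C@H]1[C@@H](OC(=O)/C(C)=C\C)C[C@@](C)(OC(C)=O)C#C | intermediate
26 | iodoalkyne of 25 (iodine on C2) | C=C1C(=O)O[C@H](C[C@H](C)CO[Si](c2ccccc2)(c2ccccc2)C(C)(C)C)[C@H]1[C@@H](OC(=O)/C(C)=C\C)C[C@@](C)(OC(C)=O)C#CI | intermediate
27 | C3 primary alcohol from 26 (silyl group removed) | C=C1C(=O)O[C@H](C[C@H](C)CO)[C@H]1[C@@H](OC(=O)/C(C)=C\C)C[C@@](C)(OC(C)=O)C#CI | intermediate
28 | seco iodoalkyne aldehyde (C3 aldehyde, C2 iodoalkyne, methylene lactone, C8 angelate, C10 acetate) | O=C[C@@H](C)C[C@H]1OC(=O)C(=C)[C@@H]1[C@@H](OC(=O)/C(C)=C\C)C[C@@](C)(OC(C)=O)C#CI | intermediate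
29 | alkynylchromium dichloride derived from 28 (chromium on C2) | O=C[C@@H](C)C[C@H]1OC(=O)C(=C)[C@@H]1[C@@H](OC(=O)/C(C)=C\C)C[C@@](C)(OC(C)=O)C#C[Cr](Cl)Cl | intermediate
30 | ten-membered cycloalkynol (C1≡C2, C3 hydroxyl), (3R,4S,6R,7S,8S,10R) | C=C1C(=O)O[C@@H]2C[C@H](C)[C@@H](O)C#C[C@](C)(OC(C)=O)C[C@H](OC(=O)/C(C)=C\C)[C@@H]12 | intermediate
31 | C3 triethylsilyl ether of 30 | C=C1C(=O)O[C@@H]2C[C@H](C)[C@@H](O[Si](CC)(CC)CC)C#C[C@](C)(OC(C)=O)C[C@H](OC(=O)/C(C)=C\C)[C@@H]12 | intermediate
32 | 4-alkylidene-2-methyl-1,3-dioxolan-2-ylium ion spanning O10 and C1 (C1=C2 with O and C3 cis), bis(triflyl)amide salt | C=C1C(=O)O[C@@H]2C[C@H](C)[C@@H](O[Si](CC)(CC)CC)/C=C3\O[C+](C)O[C@]3(C)C[C@H](OC(=O)/C(C)=C\C)[C@@H]12.[N-](S(=O)(=O)C(F)(F)F)S(=O)(=O)C(F)(F)F | intermediate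
33 | 3-O-triethylsilyl ether of the target (C1 ketone) | C=C1C(=O)O[C@@H]2C[C@H](C)[C@@H](O[Si](CC)(CC)CC)CC(=O)[C@](C)(OC(C)=O)C[C@H](OC(=O)/C(C)=C\C)[C@@H]12 | intermediate
34 | CNP0141210.5, (3S,4S,6R,7S,8S,10R)-10-acetoxy-8-angeloyloxy-3-hydroxy-1-oxogermacr-11(13)-en-6,12-olide | C=C1C(=O)O[C@@H]2C[C@H](C)[C@@H](O)CC(=O)[C@](C)(OC(C)=O)C[C@H](OC(=O)/C(C)=C\C)[C@@H]12 | target

## Step count and risks

Total: 21 steps. Longest linear sequence: 16 steps (steps 1–6 and 12–21 from 1). The citramalic branch (steps 7–11) joins at step 12.

**Step 18 (key step).** The most likely failure is poor facial selectivity at the C3 aldehyde, because the conformation of the forming ten-membered ring can override the Felkin–Anh preference of the α-methyl group. Intermolecular coupling at insufficient dilution is the second concern. The fallback replaces substrate control by reagent control. It sets out from 28, which is cyclised as described. The (3S)-epimeric cycloalkynol F1, alone or mixed with 30, is oxidised with Dess–Martin periodinane to the cyclic ynone F2. F2 is reduced by asymmetric transfer hydrogenation with RuCl(p-cymene)[(R,R)-TsDPEN] in i-PrOH; this antipode delivers hydride to the face that gives the (3R)-alkynol, and no base is present that could epimerise C4. The fallback returns to the route at 30.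

**Step 20.** The most likely failure is attack of the acetate at C2 (6-endo, the 1,3-acyloxy shift common for internal propargylic acetates), which would end in loss of the acetate and an enone oxygenated at C2. The C3 oxygen and capture of the 5-exo ion by water argue against it but do not exclude it. The fallback uses the C3 hydroxyl as the directing group and sets out from 30, so steps 19–21 are bypassed. Trans-hydrosilylation with BnMe2SiH and [Cp*Ru(MeCN)3]PF6 places silicon on the alkyne carbon remote from the free hydroxyl and gives the C1 vinylsilane F3. Tamao–Fleming oxidation (Bu4NF, then H2O2, KHCO3, MeOH/THF, 0 °C) turns the C1–Si bond into the C1 carbonyl and returns to the route at 34. The brief exposure to buffered peroxide is the price of this fallback; the enoate and the esters should tolerate it at 0 °C.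

**Step 12.** The most likely failure is erosion of the anti relationship at C8, because the β-hydroxyl of 19 can bind chromium and open the way to non-chair transition states. Dehydration of 19 before it reacts is the second concern. The fallback corrects C8 after the C–C bond is made. It sets out from 12 and 19; the C8-epimeric diol F4 is separated from the coupling, or made on purpose under zinc Barbier conditions in THF/aqueous NH4Cl if these favour it. F4 is esterified with angelic acid 22 under Mitsunobu conditions (PPh3, diisopropyl azodicarboxylate, toluene), which activate the alcohol and not the acid and invert C8. The fallback returns to the route at 24.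

**Step 13.** The most likely failure is Z-to-E isomerisation of the activated angeloyl unit to the tiglate. Acylation of the hindered C8 hydroxyl may also be slow enough for the lactone to begin migrating to O8. The fallback builds the Z alkene on the substrate and sets out from 21. The C8 hydroxyl is esterified with 2-[bis(2,2,2-trifluoroethoxy)phosphoryl]propanoic acid (DCC, DMAP, CH2Cl2) to the phosphonate ester F5; this acid has no double bond to isomerise. Still–Gennari olefination of F5 with acetaldehyde (KN(SiMe3)2, 18-crown-6, THF, −78 °C) gives the Z-trisubstituted enoate; the phosphonate is by far the most acidic site, so one equivalent of base suffices. The fallback returns to the route at 24.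

## Further compounds

F1 | step 18 | (3S)-epimer of cycloalkynol 30 | C=C1C(=O)O[C@@H]2C[C@H](C)[C@H](O)C#C[C@](C)(OC(C)=O)C[C@H](OC(=O)/C(C)=C\C)[C@@H]12
F2 | step 18 | cyclic ynone (C3 ketone, C1≡C2) | C=C1C(=O)O[C@@H]2C[C@H](C)C(=O)C#C[C@](C)(OC(C)=O)C[C@H](OC(=O)/C(C)=C\C)[C@@H]12
F3 | step 20 | C1 benzyldimethylsilyl vinylsilane of 30 (H on C2 trans to Si, C3 hydroxyl free) | C=C1C(=O)O[C@@H]2C[C@H](C)[C@@H](O)/C=C(\[Si](C)(C)Cc3ccccc3)[C@](C)(OC(C)=O)C[C@H](OC(=O)/C(C)=C\C)[C@@H]12
F4 | step 12 | C8 epimer of diol 21 | C=C1C(=O)O[C@H](C[C@H](C)CO[Si](c2ccccc2)(c2ccccc2)C(C)(C)C)[C@H]1[C@H](O)C[C@@](C)(O)C#C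
F5 | step 13 | C8 2-[bis(2,2,2-trifluoroethoxy)phosphoryl]propanoate of 21 | C=C1C(=O)O[C@H](C[C@H](C)CO[Si](c2ccccc2)(c2ccccc2)C(C)(C)C)[C@H]1[C@@H](OC(=O)C(C)P(=O)(OCC(F)(F)F)OCC(F)(F)F)C[C@@](C)(O)C#C
A1 | alternative 1 | bridged isoxazoline of the ten-membered carbocycle (C13 as silyloxymethyl) | CC(C)(C)[Si](C)(C)OC[C@@H]1C(=O)O[C@@H]2C[C@H](C)[C@@H]3CC(=NO3)[C@](C)(OC(C)=O)C[C@H](OC(=O)/C(C)=C\C)[C@@H]12
A2 | alternative 2 | (E)-cyclodec-5-enone with C3 silyl and C4 methyl | O=C1C[C@H]([Si](C)(C)c2ccccc2)[C@@H](C)/C=C/[C@H](C(=C)COCc2ccc(OC)cc2)[C@@H](O[Si](C)(C)C(C)(C)C)C[C@@]1(C)OCOC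
A3 | alternative 3 | 3-O-triethylsilyl ether of the target (identical with 33) | C=C1C(=O)O[C@@H]2C[C@H](C)[C@@H](O[Si](CC)(CC)CC)CC(=O)[C@](C)(OC(C)=O)C[C@H](OC(=O)/C(C)=C\C)[C@@H]12
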